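**Retrosynthetic overview**

1. The butenolide is made last: the target is disconnected to a terminal E-enyne and (Z)-3-iodobut-2-enoic acid (tandem Sonogashira coupling and 5-exo-dig lactonisation). The C18 aldehyde is traced back to the equatorial 4α-methyl of a gem-dimethyl precursor, oxidised from the 6α-hydroxyl by Barton nitrite photolysis.
2. The 6α,8α-diol comes from a trans-fused Δ7-6-enone (α-face epoxidation, then SmI2 for C7–O cleavage and ketone reduction).
3. Enabling feature: in ring B the oxygen-bearing C6 and the oxygen- and methyl-bearing C8 are 1,3-related through C7 and flanked by C5 and C9. C5–C6(=O)–C7–C8 is therefore the 1,4-zwitterion (enolate at C5, oxocarbenium at C8) of a 3-alkoxy-3-methylcyclobutanone, and the remaining ring-B bond C9–C10 is an E-trisubstituted alkene tethered to C5 through C4–C1 of ring A.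
4. The enone comes from that cyclobutanone by a Lewis-acid formal [4+2] that inserts C9=C10 into the C5–C8 bond (ring B by four-to-six ring expansion, ring A closed by the same C5–C10 bond). The cyclobutanone comes from a ketene and a lactate-derived isopropenyl ether ([2+2]).
5. The acyclic acid comes from 5-chloropent-1-yne, a homopropargyl zinc reagent and isopropylidene Meldrum's acid. Ring order: four-membered ring (step 6), rings A and B together (step 7), butenolide (step 16).

Key step: step 7

**Remarks on the chemistry**
- Decalin positions are numbered as in labdanes: ring A = C1–C5 and C10; ring B = C5–C10; the chain on C9 starts at C11; the C4 methyls are C18 (α) and C19 (β), the C8 methyl is C17, the C10 methyl is C20. α is the face opposite to the C10 methyl. The absolute configuration is that of sclareol.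
- Assumption: the target is taken as drawn, the open 6α-hydroxy 4α-carbaldehyde; a lactol between O6 and C18 would be its ring–chain tautomer and needs no further step.
- The sense of induction by ethyl lactate in the key step is not assigned in advance.
- The two ring stereocentres of the cyclobutanone, and C5 and C8 of the primary cycloadduct, are left undefined in name and SMILES on purpose: all isomers converge in the key step.

**Route**

Step 1
Reactants: 1 5-chloropent-1-yne
Product: 3 (E)-5-chloro-1-iodo-2-methylpent-1-ene, via alkenylalane 2 (not isolated)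
Conditions: Me3Al (2 equiv), Cp2ZrCl2 (0.2 equiv), CH2Cl2, 0 to 23 °C; then I2, THF, −30 °C
Reagents that add atoms: trimethylaluminium C[Al](C)C; iodine [I][I]
Why: Zirconocene-catalysed Negishi carboalumination adds methyl and aluminium syn across the terminal alkyne with methyl at the internal carbon, and iodinolysis with retention should give the E-alkenyl iodide that fixes the later C9=C10 geometry, the alkyl chloride being inert.

Step 2
Reactants: 3 (E)-5-chloro-1-iodo-2-methylpent-1-ene; 4 (4-bromobut-1-yn-1-yl)trimethylsilane
Product: 7 (E)-(9-chloro-6-methylnon-5-en-1-yn-1-yl)trimethylsilane, via Grignard reagent 5 (not isolated), via organozinc bromide 6 (not isolated)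
Conditions: 4, Mg, THF, 40 °C; ZnBr2, THF, 0 °C; then 3, Pd(PPh3)4 (3 mol %), THF, 23 to 45 °C
Reagents that add atoms: none
Why: Negishi cross-coupling of the alkenyl iodide with the homopropargyl zinc reagent proceeds with retention of the E geometry and should leave the alkyl chloride and the silylalkyne untouched.

Step 3
Reactants: 7 (E)-(9-chloro-6-methylnon-5-en-1-yn-1-yl)trimethylsilane; 8 isopropylidene Meldrum's acid
Product: 10 Meldrum's acid conjugate adduct, via Grignard reagent 9 (not isolated)
Conditions: 7, Mg (I2-activated), THF, reflux; then 8, CuBr·SMe2 (10 mol %), THF, −40 to 0 °C; 1 M HCl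
Reagents that add atoms: none
Why: Copper-catalysed conjugate addition of the primary Grignard reagent to the doubly activated alkylidene Meldrum's acid builds the quaternary gem-dimethyl carbon C4 that a simple enoate would resist, and no stereocentre is formed.

Step 4
Reactants: 10 Meldrum's acid conjugate adduct
Product: 11 (E)-3,3,7-trimethyl-12-(trimethylsilyl)dodec-7-en-11-ynoic acid
Conditions: DMF–H2O (10:1), 110 °C
Reagents that add atoms: water O
Why: Neutral hydrolysis of the acylal followed by decarboxylation of the malonic acid should give the 3,3-dimethyl acid without touching the alkynylsilane or the alkene.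

Step 5
Reactants: 12 ethyl lactate (enantiomer chosen for the drawn configuration of 20); 13 2-methoxypropene
Product: 15 ethyl 2-(prop-1-en-2-yloxy)propanoate, via mixed ketal 14 (not isolated)
Conditions: 13 (4 equiv), PPTS (1 mol %), CH2Cl2, 0 °C; evaporation of excess 13; then iPr2NEt, TMSOTf, CH2Cl2, 0 to 23 °C
Reagents that add atoms: none
Why: Acid-catalysed addition of the lactate hydroxyl to 2-methoxypropene gives the mixed ketal, from which the silyl triflate and amine remove the less hindered and more basic methoxy group (ketal to enol ether elimination), the lactate stereocentre not being involved.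

Step 6
Reactants: 11 (E)-3,3,7-trimethyl-12-(trimethylsilyl)dodec-7-en-11-ynoic acid; 15 ethyl 2-(prop-1-en-2-yloxy)propanoate
Product: 18 lactate-derived 3-alkoxy-3-methylcyclobutanone, via acid chloride 16 (not isolated), via ketene 17 (not isolated)
Conditions: (COCl)2, DMF (cat.), CH2Cl2, 0 to 23 °C, evaporation; then slow addition to 15 (3 equiv), Et3N, toluene, 80 °C
Reagents that add atoms: none
Why: Dehydrochlorination gives the tert-alkyl-substituted aldoketene, whose [2+2] cycloaddition with the electron-rich 1,1-disubstituted enol ether joins the ketene carbonyl carbon to the CH2 terminus and so gives the 3-alkoxy-3-methylcyclobutanone; the two new ring stereocentres are left uncontrolled because both become sp2 in step 7.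

Step 7
Reactants: 18 lactate-derived 3-alkoxy-3-methylcyclobutanone
Product: 20 trans-fused Δ7-6-enone, via lactyloxy ketone 19 (not isolated)
Conditions: TiCl4 (2 equiv), CH2Cl2 (0.005 M), −78 to −30 °C; aq. NaHCO3; crude in CH2Cl2, DBU, 23 °C
Reagents that add atoms: none
Why: TiCl4 binds the ketone and the lactate ester and ionises the strained donor–acceptor C5–C8 bond to a zwitterion (titanium enolate at C5=C6, oxocarbenium at C8); C9 of the E-alkene adds to C8 in Markovnikov (Prins-type) fashion and the tertiary cation at C10 is captured by enolate carbon C5, which is the Lewis-acid-promoted formal [4+2] cycloaddition of 3-alkoxycyclobutanones with alkenes, the closest known reaction type, used here intramolecularly. Ring B is closed by insertion of C9=C10 into the C5–C8 bond of the four-membered ring (two-atom ring expansion, four to six), and ring A is closed by the same C5–C10 bond through the C4–C1 tether in a chair–chair array like that of a polyene cyclisation. C9 and C10 are set relative to each other by the E geometry of the alkene and suprafacial addition (C10 methyl cis to the C9 chain) and absolutely by the lactate group on the oxocarbenium oxygen, which is held in a titanium chelate and shields one face of C8, as it does in the known reactions of lactate-derived alkoxycyclobutanones with aldehydes. C5 is set under thermodynamic control in the second stage, where DBU expels ethyl lactate from C8 (E1cB) to give the conjugated enone and equilibrates C5 to the trans ring fusion; C8 ends sp2, so its configuration in 19 is irrelevant. The step needs C- instead of O-alkylation of the enolate and attack of the trisubstituted alkene instead of the silylalkyne: the tether holds C5 over C10, an O-alkylated enol ether would re-ionise under the Lewis acid, and the alkynylsilane is the weaker and remote nucleophile. High dilution keeps the zwitterion from intermolecular reactions.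

Step 8
Reactants: 20 trans-fused Δ7-6-enone
Product: 21 7α,8α-epoxy ketone with free terminal alkyne
Conditions: 30% aq. H2O2, NaOH, MeOH–THF, 0 to 23 °C
Reagents that add atoms: hydrogen peroxide OO
Why: Weitz–Scheffer nucleophilic epoxidation, in which hydroperoxide adds to C8 from the α face, anti to the axial C10 methyl and the β-oriented C9 chain, so that the oxygen on C8 is α and the C8 methyl β, while the basic methanol also removes the alkynyl silyl group.

Step 9
Reactants: 21 7α,8α-epoxy ketone with free terminal alkyne
Product: 23 6α,8α-diol with but-3-ynyl chain, via hydroxy ketone 22 (not isolated)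
Conditions: SmI2 (2.5 equiv), THF–MeOH, −90 °C; then SmI2 (3 equiv), H2O, Et3N, −78 to 0 °C
Reagents that add atoms: none
Why: SmI2 cleaves the C7–O bond of the α,β-epoxy ketone (ketyl, then α-C–O scission), which keeps the 8α-hydroxyl, and further electron transfer reduces the C6 ketone through a carbanion that is protonated with the bulky samarium-bound oxygen equatorial, away from the three axial methyls on the β face, which should give the equatorial 6α-alcohol as in dissolving-metal reductions, the terminal alkyne being inert.

Step 10
Reactants: 23 6α,8α-diol with but-3-ynyl chain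
Product: 25 E-alkenyl iodide diol, via alkenylalane 24 (not isolated)
Conditions: Me3Al (5 equiv), Cp2ZrCl2 (0.5 equiv), CH2Cl2, 0 to 23 °C; then I2, THF, −30 °C; aq. Rochelle salt
Reagents that add atoms: trimethylaluminium C[Al](C)C; iodine [I][I]
Why: Negishi carboalumination (the two hydroxyls first become aluminium alkoxides) adds methyl to C13 and aluminium to C14 in syn fashion, and iodinolysis with retention should give the E-alkenyl iodide.

Step 11
Reactants: 25 E-alkenyl iodide diol; 26 ethynylmagnesium bromide
Product: 28 terminal E-enyne diol, via ethynylzinc bromide 27 (not isolated)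
Conditions: 26 (4 equiv), ZnBr2, THF, 0 °C; then 25, Pd(PPh3)4 (5 mol %), THF, 23 °C
Reagents that add atoms: none
Why: Negishi coupling of the alkenyl iodide with ethynylzinc bromide gives the terminal enyne directly with retention of the E geometry, and the zinc acetylide tolerates the free hydroxyls.

Step 12
Reactants: 28 terminal E-enyne diol
Product: 29 6α-nitrite ester
Conditions: NOCl (1.2 equiv), pyridine, −30 °C, dark
Reagents that add atoms: nitrosyl chloride O=NCl
Why: O-Nitrosation with nitrosyl chloride in pyridine is fast for the secondary 6α-hydroxyl and slow for the hindered tertiary 8α-hydroxyl, so the mononitrite of the secondary alcohol is expected.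

Step 13
Reactants: 29 6α-nitrite ester
Product: 31 C18 oxime, via C-nitroso compound 30 (not isolated)
Conditions: hν (365 nm), degassed MeCN, 10 °C; then iPrOH, 60 °C
Reagents that add atoms: none
Why: Barton nitrite photolysis, in which O–N homolysis gives the 6α-alkoxy radical that abstracts hydrogen through a six-membered transition state only from the equatorial 4α-methyl (peri to the equatorial 6α-oxygen, whereas the axial 4β, 8β and 10β methyls lie on the other face), NO recombines at C18 and the nitroso compound tautomerises to the oxime, which fixes the C4 stereocentre with the oxidised carbon α and the methyl β.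

Step 14
Reactants: 31 C18 oxime
Product: 32 6α,8α-dihydroxy 4α-carbaldehyde with enyne chain
Conditions: NaNO2, AcOH–H2O, 10 °C
Reagents that add atoms: water O
Why: Nitrous acid deoximation (N-nitrosation, hydration, loss of N2O) frees the aldehyde under mild acid, C4 being quaternary and therefore not epimerisable, and the tertiary alcohol and the enyne should survive at this temperature.

Step 15
Reactants: 33 but-2-ynoic acid
Product: 34 (Z)-3-iodobut-2-enoic acid
Conditions: NaI, AcOH, 115 °C
Reagents that add atoms: sodium iodide [Na+].[I-]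
Why: Hydroiodination of the ynoic acid with iodide in acetic acid is an anti addition (iodide at C3, proton at C2 from the opposite side), which gives the Z acid needed for lactonisation.

Step 16
Reactants: 32 6α,8α-dihydroxy 4α-carbaldehyde with enyne chain; 34 (Z)-3-iodobut-2-enoic acid
Product: 35 CNP0278517.1
Conditions: Pd(PPh3)4 (5 mol %), CuI (10 mol %), Et3N, MeCN, 23 °C, dark
Reagents that add atoms: none
Why: Tandem Sonogashira coupling and 5-exo-dig lactonisation, in which the Z-enynoic acid formed in the flask cyclises by anti oxymetalation of the alkyne to give the Z-ylidene butenolide, while the E-alkene from step 10 is retained and the aldehyde and hydroxyls are spectators.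

**Compound list**

1 | 5-chloropent-1-yne | C#CCCCCl | starting material
2 | (E)-(5-chloro-2-methylpent-1-enyl)dimethylalane | ClCCC/C(C)=C/[Al](C)C | intermediate
3 | (E)-5-chloro-1-iodo-2-methylpent-1-ene | ClCCC/C(C)=C/I | intermediate
4 | (4-bromobut-1-yn-1-yl)trimethylsilane | C[Si](C)(C)C#CCCBr | starting material
5 | [4-(trimethylsilyl)but-3-ynyl]magnesium bromide | C[Si](C)(C)C#CCC[Mg]Br | intermediate
6 | [4-(trimethylsilyl)but-3-ynyl]zinc bromide | C[Si](C)(C)C#CCC[Zn]Br | intermediate
7 | (E)-(9-chloro-6-methylnon-5-en-1-yn-1-yl)trimethylsilane | ClCCC/C(C)=C/CCC#C[Si](C)(C)C | intermediate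
8 | 2,2-dimethyl-5-(propan-2-ylidene)-1,3-dioxane-4,6-dione (isopropylidene Meldrum's acid) | CC(C)=C1C(=O)OC(C)(C)OC1=O | starting material
9 | [(4E)-4-methyl-9-(trimethylsilyl)non-4-en-8-yn-1-yl]magnesium chloride | Cl[Mg]CCC/C(C)=C/CCC#C[Si](C)(C)C | intermediate
10 | 2,2-dimethyl-5-[(6E)-2,6-dimethyl-11-(trimethylsilyl)undec-6-en-10-yn-2-yl]-1,3-dioxane-4,6-dione | CC1(C)OC(=O)C(C(=O)O1)C(C)(C)CCC/C(C)=C/CCC#C[Si](C)(C)C | intermediate
11 | (E)-3,3,7-trimethyl-12-(trimethylsilyl)dodec-7-en-11-ynoic acid | OC(=O)CC(C)(C)CCC/C(C)=C/CCC#C[Si](C)(C)C | intermediate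
12 | ethyl lactate (one enantiomer, drawn without its configuration here and in its derivatives) | CCOC(=O)C(C)O | starting material
13 | 2-methoxypropene | COC(C)=C | starting material
14 | ethyl 2-[(2-methoxypropan-2-yl)oxy]propanoate | CCOC(=O)C(C)OC(C)(C)OC | intermediate
15 | ethyl 2-(prop-1-en-2-yloxy)propanoate | CCOC(=O)C(C)OC(C)=C | intermediate
16 | (E)-3,3,7-trimethyl-12-(trimethylsilyl)dodec-7-en-11-ynoyl chloride | ClC(=O)CC(C)(C)CCC/C(C)=C/CCC#C[Si](C)(C)C | intermediate
17 | (7E)-3,3,7-trimethyl-12-(trimethylsilyl)dodeca-1,7-dien-11-yn-1-one (ketene) | O=C=CC(C)(C)CCC/C(C)=C/CCC#C[Si](C)(C)C | intermediate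
18 | ethyl 2-({1-methyl-3-oxo-2-[(6E)-2,6-dimethyl-11-(trimethylsilyl)undec-6-en-10-yn-2-yl]cyclobutyl}oxy)propanoate, mixture of diastereomers at the two ring stereocentres | CCOC(=O)C(C)OC1(C)CC(=O)C1C(C)(C)CCC/C(C)=C/CCC#C[Si](C)(C)C | intermediate
19 | 4,4,8,10β-tetramethyl-9β-[4-(trimethylsilyl)but-3-ynyl]decalin-6-one carrying the 1-ethoxy-1-oxopropan-2-yloxy group on C8 (C5 and C8 epimers) | C[Si](C)(C)C#CCC[C@@H]1[C@@]2(C)CCCC(C)(C)C2C(=O)CC1(C)OC(C)C(=O)OCC | intermediate
20 | 4,4,8,10β-tetramethyl-9β-[4-(trimethylsilyl)but-3-ynyl]-5α-octal-7-en-6-one; (4S,4aR,8aS)-3,4a,8,8-tetramethyl-4-[4-(trimethylsilyl)but-3-yn-1-yl]-4a,5,6,7,8,8a-hexahydronaphthalen-1(4H)-one | C[Si](C)(C)C#CCC[C@@H]1[C@@]2(C)CCCC(C)(C)[C@@H]2C(=O)C=C1C | intermediate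
21 | 9β-(but-3-ynyl)-7α,8α-epoxy-4,4,8β,10β-tetramethyl-5α-decalin-6-one | C#CCC[C@@H]1[C@@]2(C)CCCC(C)(C)[C@@H]2C(=O)[C@H]3O[C@]31C | intermediate
22 | 9β-(but-3-ynyl)-8α-hydroxy-4,4,8β,10β-tetramethyl-5α-decalin-6-one | C#CCC[C@@H]1[C@@]2(C)CCCC(C)(C)[C@@H]2C(=O)C[C@@]1(C)O | intermediate
23 | 9β-(but-3-ynyl)-4,4,8β,10β-tetramethyl-5α-decalin-6α,8α-diol | C#CCC[C@@H]1[C@@]2(C)CCCC(C)(C)[C@@H]2[C@@H](O)C[C@@]1(C)O | intermediate
24 | 9β-[(3E)-4-(dimethylalumanyl)-3-methylbut-3-enyl]-4,4,8β,10β-tetramethyl-5α-decalin-6α,8α-diyl bis(dimethylaluminium) alkoxide | C[Al](C)/C=C(\C)CC[C@@H]1[C@@]2(C)CCCC(C)(C)[C@@H]2[C@@H](O[Al](C)C)C[C@@]1(C)O[Al](C)C | intermediate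
25 | 9β-[(3E)-4-iodo-3-methylbut-3-enyl]-4,4,8β,10β-tetramethyl-5α-decalin-6α,8α-diol | I/C=C(\C)CC[C@@H]1[C@@]2(C)CCCC(C)(C)[C@@H]2[C@@H](O)C[C@@]1(C)O | intermediate
26 | ethynylmagnesium bromide | C#C[Mg]Br | starting material
27 | ethynylzinc bromide | C#C[Zn]Br | intermediate
28 | 4,4,8β,10β-tetramethyl-9β-[(3E)-3-methylhex-3-en-5-ynyl]-5α-decalin-6α,8α-diol | C#C/C=C(\C)CC[C@@H]1[C@@]2(C)CCCC(C)(C)[C@@H]2[C@@H](O)C[C@@]1(C)O | intermediate
29 | 8α-hydroxy-4,4,8β,10β-tetramethyl-9β-[(3E)-3-methylhex-3-en-5-ynyl]-5α-decalin-6α-yl nitrite | C#C/C=C(\C)CC[C@@H]1[C@@]2(C)CCCC(C)(C)[C@@H]2[C@@H](ON=O)C[C@@]1(C)O | intermediate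
30 | 4β,8β,10β-trimethyl-9β-[(3E)-3-methylhex-3-en-5-ynyl]-4α-(nitrosomethyl)-5α-decalin-6α,8α-diol | C#C/C=C(\C)CC[C@@H]1[C@@]2(C)CCC[C@@](C)(CN=O)[C@@H]2[C@@H](O)C[C@@]1(C)O | intermediate
31 | (E)-oxime of 6α,8α-dihydroxy-4β,8β,10β-trimethyl-9β-[(3E)-3-methylhex-3-en-5-ynyl]-5α-decalin-4α-carbaldehyde | C#C/C=C(\C)CC[C@@H]1[C@@]2(C)CCC[C@@](C)(/C=N/O)[C@@H]2[C@@H](O)C[C@@]1(C)O | intermediate
32 | 6α,8α-dihydroxy-4β,8β,10β-trimethyl-9β-[(3E)-3-methylhex-3-en-5-ynyl]-5α-decalin-4α-carbaldehyde | C#C/C=C(\C)CC[C@@H]1[C@@]2(C)CCC[C@@](C)(C=O)[C@@H]2[C@@H](O)C[C@@]1(C)O | intermediate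
33 | but-2-ynoic acid | CC#CC(=O)O | starting material
34 | (Z)-3-iodobut-2-enoic acid | C/C(I)=C/C(=O)O | intermediate
35 | CNP0278517.1; (1R,4aS,5R,6R,8S,8aR)-6,8-dihydroxy-1,4a,6-trimethyl-5-{(3E)-3-methyl-5-[(2Z)-3-methyl-5-oxofuran-2(5H)-ylidene]pent-3-en-1-yl}decahydronaphthalene-1-carbaldehyde | CC1=CC(=O)O/C1=C\C=C(/C)CC[C@@H]1[C@@]2(C)CCC[C@@](C)(C=O)[C@@H]2[C@@H](O)C[C@@]1(C)O | target

**Step count**

Total: 16 steps. Longest linear sequence: 14 steps (steps 1–4, 6–14 and 16); steps 5 and 15 are one-step side branches.

**Steps most likely to fail, with fallbacks**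

Step 7. The lactate group may discriminate the two faces of the oxocarbenium poorly, so that both enantiomeric series form; proton transfer within the zwitterion to an open-chain β-alkoxy enone is a second loss channel. The fallback gives up auxiliary control and resolves instead. It sets out from acid 11. Under the conditions of step 6, but with commercial 2-methoxypropene 13 in place of 15, the racemic 3-methoxy-3-methylcyclobutanone F1 is made. EtAlCl2 in CH2Cl2 at −78 °C, the usual promoter for this cycloaddition with simple alkoxy groups, should give the racemic 8-methoxy cycloadduct F2. DBU then eliminates methanol to the racemic enone, that is 20 together with its enantiomer F3. The enantiomers are separated by preparative chromatography on a chiral stationary phase (amylose carbamate), and 20 re-enters the route at step 8.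

Step 6. Closure of the crowded C5–C8 bond in the ketene–enol ether zwitterion may lose to proton transfer (open-chain β-alkoxy enone) or to ketene dimerisation. The fallback replaces the ketene by a keteniminium ion, which does not dimerise and is far more electrophilic. It sets out from acid 11. Acid chloride 16 and dimethylamine give the N,N-dimethylamide F4. Tf2O and 2,6-di-tert-butyl-4-methylpyridine in CH2Cl2 at −20 °C convert it into the keteniminium triflate F5. Its [2+2] cycloaddition with enol ether 15 gives the cyclobutaniminium triflate F6, which aqueous NaHCO3 hydrolyses to cyclobutanone 18, where the route continues with step 7.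

Step 9. The protonation that fixes C6 may show poor facial selectivity and deliver the axial 6β-alcohol. The fallback separates the two reductions and sets C6 by equilibration. It sets out from epoxy ketone 21. Only the first stage (SmI2, THF–MeOH, −90 °C) is run and hydroxy ketone 22 is isolated. NaBH4 in MeOH should attack from the open α face and give the 6β-epimer F7. Heating F7 with Al(OiPr)3 in isopropanol containing a little acetone (Meerwein–Ponndorf–Verley/Oppenauer equilibration) should move the axial hydroxyl, which is syn-axial to the C8 and C10 methyls, to the equatorial position, and so give diol 23, where the route continues with step 10.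

Further compounds

F1 | step 7 | 3-methoxy-3-methyl-2-[(6E)-2,6-dimethyl-11-(trimethylsilyl)undec-6-en-10-yn-2-yl]cyclobutan-1-one (racemic mixture of diastereomers) | COC1(C)CC(=O)C1C(C)(C)CCC/C(C)=C/CCC#C[Si](C)(C)C
F2 | step 7 | racemic 8-methoxy-4,4,8,10β-tetramethyl-9β-[4-(trimethylsilyl)but-3-ynyl]decalin-6-one (one enantiomer drawn, C5 and C8 epimers) | C[Si](C)(C)C#CCC[C@@H]1[C@@]2(C)CCCC(C)(C)C2C(=O)CC1(C)OC
F3 | step 7 | enantiomer of enone 20 | C[Si](C)(C)C#CCC[C@H]1[C@]2(C)CCCC(C)(C)[C@H]2C(=O)C=C1C
F4 | step 6 | (E)-N,N,3,3,7-pentamethyl-12-(trimethylsilyl)dodec-7-en-11-ynamide | CN(C)C(=O)CC(C)(C)CCC/C(C)=C/CCC#C[Si](C)(C)C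
F5 | step 6 | keteniminium triflate derived from F4 | C[N+](C)=C=CC(C)(C)CCC/C(C)=C/CCC#C[Si](C)(C)C.[O-]S(=O)(=O)C(F)(F)F
F6 | step 6 | N,N-dimethylcyclobutaniminium triflate corresponding to 18 | CCOC(=O)C(C)OC1(C)CC(=[N+](C)C)C1C(C)(C)CCC/C(C)=C/CCC#C[Si](C)(C)C.[O-]S(=O)(=O)C(F)(F)F
F7 | step 9 | 9β-(but-3-ynyl)-4,4,8β,10β-tetramethyl-5α-decalin-6β,8α-diol (6β-epimer of 23) | C#CCC[C@@H]1[C@@]2(C)CCCC(C)(C)[C@@H]2[C@H](O)C[C@@]1(C)O
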